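## Retrosynthetic overview

1. Target ⇐ allylic oxidation, desilylation and acetylation ⇐ Heck union of a core-bound iodovinyl unit with myrcene (gives the all-conjugated triene).
2. trans-2-Alkenylcyclopentanol ⇐ SN2 opening of a spiro cyclopentene oxide (hydroxyl-directed epoxidation) ⇐ spiro cyclopentanone (Shapiro reaction).
3. Key step: one-flask gold-catalysed alkyne carbocyclization / semipinacol ring expansion / iododeauration of a silylene-tethered 1-alkenylcyclobutanol. The cyclohexane closes first (C6–C7 bond), then the cyclobutane expands to the cyclopentanone, so both rings of the spiro[4.5]decane form in one operation; C5, C6 and the exocyclic alkene geometry are set from C10.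
4. Cascade substrate ⇐ cyclobutanone + alkenylstannane (trans-hydrostannation of a tertiary propargylic alcohol).
5. Propargylic alcohol (C10 stereocentre) ⇐ Sharpless epoxidation / Takano–Yadav alkyne synthesis / alkylation of an allylic alcohol made from methyl vinyl ketone, a propargyl silyl ether and a phosphonoacetate.

Assumption: the core keeps one fixed numbering in all names (C1 = CHOH, C2 = CH bearing the trienyl chain, C5 = spiro carbon, C6 = CH bearing the hydroxypropyl chain, C7 = ring carbon of the enal, C10 = C(CH3)OH; target = 1S,2S,5S,6R,10S), CIP descriptors refer to it, and TBS = tert-butyldimethylsilyl.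

## Route

Step 1
Reactants: 1 tert-butyldimethyl(prop-2-yn-1-yloxy)silane; 2 but-3-en-2-one
Product: 3 7-(TBS-oxy)hept-5-yn-2-one
Conditions: Pd(OAc)2 (5 mol %), PMe3 (20 mol %), acetone, 60 °C
Reagents that add atoms: none
Why: Palladium-catalysed conjugate hydroalkynylation of the vinyl ketone joins the alkyne terminus to the β-carbon with full atom economy and creates no stereocentre.

Step 2
Reactants: 3 7-(TBS-oxy)hept-5-yn-2-one; 4 triethyl phosphonoacetate
Product: 5 ethyl (2E)-8-(TBS-oxy)-3-methyloct-2-en-6-ynoate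
Conditions: NaH, THF, 0 °C to rt
Reagents that add atoms: none
Why: Horner–Wadsworth–Emmons olefination of the methyl ketone gives mainly the E-enoate (about 4:1); the minor Z isomer is removed by chromatography here or after step 3.

Step 3
Reactants: 5 ethyl (2E)-8-(TBS-oxy)-3-methyloct-2-en-6-ynoate
Product: 6 (2E)-8-(TBS-oxy)-3-methyloct-2-en-6-yn-1-ol
Conditions: i-Bu2AlH (2.2 equiv), CH2Cl2, −78 °C
Reagents that add atoms: none
Why: 1,2-Reduction of the conjugated ester by the aluminium hydride gives the allylic alcohol without touching the alkyne or the silyl ether.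

Step 4
Reactants: 6 (2E)-8-(TBS-oxy)-3-methyloct-2-en-6-yn-1-ol
Product: 7 [(2S,3S)-3-methyl-3-[5-(TBS-oxy)pent-3-yn-1-yl]oxiran-2-yl]methanol
Conditions: Ti(OiPr)4 (10 mol %), L-(+)-diethyl tartrate (12 mol %), t-BuOOH, 4 Å MS, CH2Cl2, −20 °C
Reagents that add atoms: tert-butyl hydroperoxide, CC(C)(C)OO
Why: Sharpless asymmetric epoxidation with the L-(+)-tartrate epoxidises the E-allylic alcohol on the face that gives the (2S,3S) epoxide (as for geraniol), which fixes the absolute configuration of the future C10.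

Step 5
Reactants: 7 [(2S,3S)-3-methyl-3-[5-(TBS-oxy)pent-3-yn-1-yl]oxiran-2-yl]methanol
Product: 8 (2R,3S)-2-(chloromethyl)-3-methyl-3-[5-(TBS-oxy)pent-3-yn-1-yl]oxirane
Conditions: PPh3, N-chlorosuccinimide, THF, 0 °C
Reagents that add atoms: N-chlorosuccinimide, O=C1CCC(=O)N1Cl
Why: Appel-type chlorination of the primary alcohol under neutral conditions leaves the epoxide and both stereocentres intact.

Step 6
Reactants: 8 (2R,3S)-2-(chloromethyl)-3-methyl-3-[5-(TBS-oxy)pent-3-yn-1-yl]oxirane; 9 tert-butyl(3-iodopropoxy)dimethylsilane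
Product: 11 (6S)-1,11-bis(TBS-oxy)-6-methylundeca-4,9-diyn-6-ol, via dilithium alkynide alkoxide 10 (not isolated)
Conditions: LiN(i-Pr)2 (3.3 equiv), THF, −78 to −20 °C; then 9, HMPA, −20 °C to rt
Reagents that add atoms: none
Why: Takano–Yadav double elimination of the epoxy chloride gives the tertiary propargylic alkoxide without breaking any bond at the carbinol carbon, so its configuration is kept (S), and the acetylide formed in the same flask is C-alkylated by the primary iodide.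

Step 7
Reactants: 11 (6S)-1,11-bis(TBS-oxy)-6-methylundeca-4,9-diyn-6-ol
Product: 12 (4Z,6S)-1,11-bis(TBS-oxy)-6-methyl-5-(tributylstannyl)undec-4-en-9-yn-6-ol
Conditions: Bu3SnH (1.05 equiv), [Cp*RuCl]4 (1.5 mol %), CH2Cl2, rt
Reagents that add atoms: tributyltin hydride, CCCC[SnH](CCCC)CCCC
Why: Hydroxyl-directed ruthenium-catalysed trans-hydrostannation puts tin on the alkyne carbon next to the carbinol and hydrogen trans to it (4Z), while the remote alkyne, which has no protic directing group, reacts much more slowly.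

Step 8
Reactants: 12 (4Z,6S)-1,11-bis(TBS-oxy)-6-methyl-5-(tributylstannyl)undec-4-en-9-yn-6-ol; 13 cyclobutanone
Product: 16 (8S,9Z)-9-[4-(TBS-oxy)butylidene]-6,6,8-trimethyl-8-[5-(TBS-oxy)pent-3-yn-1-yl]-5,7-dioxa-6-silaspiro[3.5]nonane, via lithium alkoxide vinyllithium 14 (not isolated), via dilithium diolate 15 (not isolated)
Conditions: n-BuLi (2.1 equiv), THF, −78 °C; then 13, −78 °C; then Me2SiCl2, −78 °C to rt
Reagents that add atoms: dichlorodimethylsilane, C[Si](C)(Cl)Cl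
Why: Tin–lithium exchange keeps the alkene geometry, the vinyllithium adds 1,2 to the strained ketone, and the dilithium 1,3-diolate is closed to the six-membered silylene acetal, so the propyl chain ends cis to the cyclobutanol carbon.

Step 9
Reactants: 16 (8S,9Z)-9-[4-(TBS-oxy)butylidene]-6,6,8-trimethyl-8-[5-(TBS-oxy)pent-3-yn-1-yl]-5,7-dioxa-6-silaspiro[3.5]nonane
Product: 18 (5R,6S,7E,10S)-10-hydroxy-7-[1-iodo-2-(TBS-oxy)ethylidene]-10-methyl-6-[3-(TBS-oxy)propyl]spiro[4.5]decan-1-one, via N-silylsuccinimide ether 17 (not isolated)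
Conditions: Ph3PAuNTf2 (5 mol %), N-iodosuccinimide (1.2 equiv), CH2Cl2, −20 °C; then MeOH, PPTS (cat.), 0 °C
Reagents that add atoms: N-iodosuccinimide, O=C1CCC(=O)N1I
Why: Proposed new method: the cationic monovalent gold complex activates the alkyne, C6 of the trisubstituted alkene attacks the distal alkyne carbon C7 (6-exo-dig) anti to gold, the developing C5 cation is quenched by antiperiplanar 1,2-shift of a cyclobutane CH2 (semipinacol ring expansion to the cyclopentanone), and the vinylgold is iododeaurated by NIS with retention while succinimide takes over the silyl group; the dioxasilinane tether holds the C10–O bond in the alkene plane so that the alkyne tether and the C10 methyl lie on opposite faces, which fixes C5 and C6 relative to C10 (C4 cis to CH3, C1 and the propyl chain cis to the C10 oxygen) and puts iodine trans to C6; the closest known reaction types are the gold-catalysed enyne carbocyclization/pinacol shift of silyloxy enynes, the semipinacol ring expansion of 1-alkenylcyclobutanols and the iododeauration of vinylgold intermediates.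

Step 10
Reactants: 18 (5R,6S,7E,10S)-10-hydroxy-7-[1-iodo-2-(TBS-oxy)ethylidene]-10-methyl-6-[3-(TBS-oxy)propyl]spiro[4.5]decan-1-one
Product: 19 (5R,6R,7Z,10S)-10-hydroxy-10-methyl-7-[1-(TBS-oxy)propan-2-ylidene]-6-[3-(TBS-oxy)propyl]spiro[4.5]decan-1-one
Conditions: SnMe4, Pd2(dba)3 (5 mol %), AsPh3, CuI, NMP, 60 °C
Reagents that add atoms: tetramethylstannane, C[Sn](C)(C)C
Why: Stille cross-coupling replaces iodine by methyl with retention of the alkene geometry under neutral conditions that spare the base-sensitive β-hydroxy ketone.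

Step 11
Reactants: 19 (5R,6R,7Z,10S)-10-hydroxy-10-methyl-7-[1-(TBS-oxy)propan-2-ylidene]-6-[3-(TBS-oxy)propyl]spiro[4.5]decan-1-one
Product: 20 (1E,5S,6R,7Z,10S)-2,4,6-triisopropylbenzenesulfonylhydrazone of 19
Conditions: 2,4,6-triisopropylbenzenesulfonyl hydrazide, HCl (cat.), THF, rt
Reagents that add atoms: 2,4,6-triisopropylbenzenesulfonyl hydrazide, CC(C)c1cc(C(C)C)c(S(=O)(=O)NN)c(C(C)C)c1
Why: Acid-catalysed condensation gives the hydrazone with the sulfonamide nitrogen anti to the quaternary C5, that is syn to the only α-CH2 (C2).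

Step 12
Reactants: 20 (1E,5S,6R,7Z,10S)-2,4,6-triisopropylbenzenesulfonylhydrazone of 19
Product: 22 (5R,6R,7Z,10S)-10-methyl-7-[1-(TBS-oxy)propan-2-ylidene]-6-[3-(TBS-oxy)propyl]spiro[4.5]dec-1-en-10-ol, via C1 vinyllithium alkoxide 21 (not isolated)
Conditions: n-BuLi (3.3 equiv), THF, −78 to 0 °C; then H2O
Reagents that add atoms: none
Why: Shapiro reaction: after deprotonation of OH and NH, syn α-deprotonation at C2 and loss of sulfinate and dinitrogen give the C1 vinyllithium, which is protonated to the C1=C2 alkene.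

Step 13
Reactants: 22 (5R,6R,7Z,10S)-10-methyl-7-[1-(TBS-oxy)propan-2-ylidene]-6-[3-(TBS-oxy)propyl]spiro[4.5]dec-1-en-10-ol
Product: 23 (1R,2S,5S,6R,7Z,10S)-1,2-epoxy-10-methyl-7-[1-(TBS-oxy)propan-2-ylidene]-6-[3-(TBS-oxy)propyl]spiro[4.5]decan-10-ol
Conditions: VO(acac)2 (5 mol %), t-BuOOH, CH2Cl2, 0 °C to rt
Reagents that add atoms: tert-butyl hydroperoxide, CC(C)(C)OO
Why: Vanadium-catalysed epoxidation directed by the homoallylic tertiary C10 hydroxyl delivers oxygen to the cyclopentene face syn to C10 and leaves the hindered tetrasubstituted alkene, which has no suitably placed hydroxyl, untouched.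

Step 14
Reactants: 24 3-(trimethylsilyl)prop-2-yn-1-ol
Product: 25 (2Z)-2-(tributylstannyl)-3-(trimethylsilyl)prop-2-en-1-ol
Conditions: Bu3SnH (1.05 equiv), [Cp*RuCl]4 (1.5 mol %), CH2Cl2, rt
Reagents that add atoms: tributyltin hydride, CCCC[SnH](CCCC)CCCC
Why: Hydroxyl-directed ruthenium-catalysed trans-hydrostannation puts tin next to the CH2OH group and hydrogen trans to it, so tin and silicon end cis.

Step 15
Reactants: 23 (1R,2S,5S,6R,7Z,10S)-1,2-epoxy-10-methyl-7-[1-(TBS-oxy)propan-2-ylidene]-6-[3-(TBS-oxy)propyl]spiro[4.5]decan-10-ol; 25 (2Z)-2-(tributylstannyl)-3-(trimethylsilyl)prop-2-en-1-ol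
Product: 27 (1S,2S,5S,6R,7Z,10S)-2-[(1E)-3-hydroxy-1-(trimethylsilyl)prop-1-en-2-yl]-10-methyl-7-[1-(TBS-oxy)propan-2-ylidene]-6-[3-(TBS-oxy)propyl]spiro[4.5]decane-1,10-diol, via lithium alkoxide vinyllithium 26 (not isolated)
Conditions: 25, n-BuLi (2 equiv), THF, −78 °C; then 23 (pre-treated with n-BuLi, 1 equiv), BF3·OEt2, −78 °C
Reagents that add atoms: none
Why: BF3-assisted SN2 opening of the epoxide by the alkenyllithium occurs at C2, remote from the quaternary C5, with inversion, so the alkenyl group enters anti to the C1 oxygen (trans-1,2) and C1 keeps the configuration set in step 13; tin–lithium exchange keeps silicon cis to the new C–C bond.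

Step 16
Reactants: 27 (1S,2S,5S,6R,7Z,10S)-2-[(1E)-3-hydroxy-1-(trimethylsilyl)prop-1-en-2-yl]-10-methyl-7-[1-(TBS-oxy)propan-2-ylidene]-6-[3-(TBS-oxy)propyl]spiro[4.5]decane-1,10-diol
Product: 28 (1S,2S,5S,6R,7Z,10S)-2-[(1E)-3-acetoxy-1-(trimethylsilyl)prop-1-en-2-yl]-10-methyl-7-[1-(TBS-oxy)propan-2-ylidene]-6-[3-(TBS-oxy)propyl]spiro[4.5]decane-1,10-diol
Conditions: Ac2O (1.1 equiv), 2,4,6-collidine, CH2Cl2, −20 to 0 °C
Reagents that add atoms: acetic anhydride, CC(=O)OC(C)=O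
Why: The unhindered primary allylic hydroxyl is acylated far faster than the neopentyl-type secondary C1 hydroxyl and the tertiary C10 hydroxyl.

Step 17
Reactants: 28 (1S,2S,5S,6R,7Z,10S)-2-[(1E)-3-acetoxy-1-(trimethylsilyl)prop-1-en-2-yl]-10-methyl-7-[1-(TBS-oxy)propan-2-ylidene]-6-[3-(TBS-oxy)propyl]spiro[4.5]decane-1,10-diol
Product: 29 (1S,2S,5S,6R,7Z,10S)-2-[(1E)-3-acetoxy-1-iodoprop-1-en-2-yl]-10-methyl-7-[1-(TBS-oxy)propan-2-ylidene]-6-[3-(TBS-oxy)propyl]spiro[4.5]decane-1,10-diol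
Conditions: N-iodosuccinimide (1.1 equiv), (CF3)2CHOH, 0 °C
Reagents that add atoms: N-iodosuccinimide, O=C1CCC(=O)N1I
Why: Iododesilylation of the vinylsilane (ipso substitution through the β-silyl cation) proceeds with retention and gives the vinyl iodide with iodine cis to C2.

Step 18
Reactants: 29 (1S,2S,5S,6R,7Z,10S)-2-[(1E)-3-acetoxy-1-iodoprop-1-en-2-yl]-10-methyl-7-[1-(TBS-oxy)propan-2-ylidene]-6-[3-(TBS-oxy)propyl]spiro[4.5]decane-1,10-diol; 30 7-methyl-3-methylideneocta-1,6-diene (myrcene)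
Product: 31 (1S,2S,5S,6R,7Z,10S)-2-[(2E,4E)-1-acetoxy-10-methyl-6-methylideneundeca-2,4,9-trien-2-yl]-10-methyl-7-[1-(TBS-oxy)propan-2-ylidene]-6-[3-(TBS-oxy)propyl]spiro[4.5]decane-1,10-diol
Conditions: Pd(OAc)2 (10 mol %), n-Bu4NCl, NaHCO3, DMF, 50 °C, myrcene (5 equiv)
Reagents that add atoms: none
Why: Mizoroki–Heck reaction under phosphine-free Jeffery conditions: the alkenylpalladium adds to the unsubstituted vinyl terminus of the diene and β-hydride elimination gives the new E-alkene in conjugation, with retention at the trisubstituted alkene.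

Step 19
Reactants: 31 (1S,2S,5S,6R,7Z,10S)-2-[(2E,4E)-1-acetoxy-10-methyl-6-methylideneundeca-2,4,9-trien-2-yl]-10-methyl-7-[1-(TBS-oxy)propan-2-ylidene]-6-[3-(TBS-oxy)propyl]spiro[4.5]decane-1,10-diol
Product: 32 (1S,2S,5S,6R,7Z,10S)-2-[(2E,4E)-1-acetoxy-10-methyl-6-methylideneundeca-2,4,9-trien-2-yl]-7-(1-hydroxypropan-2-ylidene)-6-(3-hydroxypropyl)-10-methylspiro[4.5]decane-1,10-diol
Conditions: HF·pyridine, pyridine, THF, 0 °C to rt
Reagents that add atoms: none
Why: Buffered fluoride cleaves both primary silyl ethers and leaves the allylic acetate and the triene intact.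

Step 20
Reactants: 32 (1S,2S,5S,6R,7Z,10S)-2-[(2E,4E)-1-acetoxy-10-methyl-6-methylideneundeca-2,4,9-trien-2-yl]-7-(1-hydroxypropan-2-ylidene)-6-(3-hydroxypropyl)-10-methylspiro[4.5]decane-1,10-diol
Product: 33 (2Z)-2-[(1S,2S,5S,6R,10S)-2-[(2E,4E)-1-acetoxy-10-methyl-6-methylideneundeca-2,4,9-trien-2-yl]-1,10-dihydroxy-6-(3-hydroxypropyl)-10-methylspiro[4.5]decan-7-ylidene]propanal (CNP0204268.2)
Conditions: MnO2 (20 equiv), CH2Cl2, rt
Reagents that add atoms: none
Why: Activated manganese dioxide oxidises only the allylic primary alcohol to the enal, with retention of the tetrasubstituted alkene geometry, and does not touch the saturated primary, secondary and tertiary hydroxyls.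

## Compound list

1 | tert-butyldimethyl(prop-2-yn-1-yloxy)silane | C#CCO[Si](C)(C)C(C)(C)C | starting material
2 | but-3-en-2-one | CC(=O)C=C | starting material
3 | 7-(TBS-oxy)hept-5-yn-2-one | CC(=O)CCC#CCO[Si](C)(C)C(C)(C)C | intermediate
4 | triethyl phosphonoacetate | CCOC(=O)CP(=O)(OCC)OCC | starting material
5 | ethyl (2E)-8-(TBS-oxy)-3-methyloct-2-en-6-ynoate | CCOC(=O)/C=C(\C)CCC#CCO[Si](C)(C)C(C)(C)C | intermediate
6 | (2E)-8-(TBS-oxy)-3-methyloct-2-en-6-yn-1-ol | OC/C=C(\C)CCC#CCO[Si](C)(C)C(C)(C)C | intermediate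
7 | [(2S,3S)-3-methyl-3-[5-(TBS-oxy)pent-3-yn-1-yl]oxiran-2-yl]methanol | OC[C@@H]1O[C@@]1(C)CCC#CCO[Si](C)(C)C(C)(C)C | intermediate
8 | (2R,3S)-2-(chloromethyl)-3-methyl-3-[5-(TBS-oxy)pent-3-yn-1-yl]oxirane | ClC[C@@H]1O[C@@]1(C)CCC#CCO[Si](C)(C)C(C)(C)C | intermediate
9 | tert-butyl(3-iodopropoxy)dimethylsilane | ICCCO[Si](C)(C)C(C)(C)C | starting material
10 | dilithium alkynide alkoxide from 8 | [Li+].[Li+].[C-]#C[C@@](C)([O-])CCC#CCO[Si](C)(C)C(C)(C)C | intermediate
11 | (6S)-1,11-bis(TBS-oxy)-6-methylundeca-4,9-diyn-6-ol | C[C@@](O)(C#CCCCO[Si](C)(C)C(C)(C)C)CCC#CCO[Si](C)(C)C(C)(C)C | intermediate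
12 | (4Z,6S)-1,11-bis(TBS-oxy)-6-methyl-5-(tributylstannyl)undec-4-en-9-yn-6-ol | C[C@@](O)(/C(=C/CCCO[Si](C)(C)C(C)(C)C)[Sn](CCCC)(CCCC)CCCC)CCC#CCO[Si](C)(C)C(C)(C)C | intermediate
13 | cyclobutanone | O=C1CCC1 | starting material
14 | lithium alkoxide vinyllithium from 12 | [Li+].[Li]/C(=C\CCCO[Si](C)(C)C(C)(C)C)[C@@](C)([O-])CCC#CCO[Si](C)(C)C(C)(C)C | intermediate
15 | dilithium diolate (cyclobutanone adduct) | [Li+].[Li+].[O-]C1(CCC1)/C(=C\CCCO[Si](C)(C)C(C)(C)C)[C@@](C)([O-])CCC#CCO[Si](C)(C)C(C)(C)C | intermediate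
16 | (8S,9Z)-9-[4-(TBS-oxy)butylidene]-6,6,8-trimethyl-8-[5-(TBS-oxy)pent-3-yn-1-yl]-5,7-dioxa-6-silaspiro[3.5]nonane | C[Si]1(C)OC2(CCC2)/C(=C\CCCO[Si](C)(C)C(C)(C)C)[C@](C)(CCC#CCO[Si](C)(C)C(C)(C)C)O1 | intermediate
17 | N-silylsuccinimide ether of 18 (C10–O–SiMe2–succinimide) | O=C1CCC[C@]12[C@H](CCCO[Si](C)(C)C(C)(C)C)/C(=C(/I)CO[Si](C)(C)C(C)(C)C)CC[C@]2(C)O[Si](C)(C)N3C(=O)CCC3=O | intermediate
18 | (5R,6S,7E,10S)-10-hydroxy-7-[1-iodo-2-(TBS-oxy)ethylidene]-10-methyl-6-[3-(TBS-oxy)propyl]spiro[4.5]decan-1-one | O=C1CCC[C@]12[C@H](CCCO[Si](C)(C)C(C)(C)C)/C(=C(/I)CO[Si](C)(C)C(C)(C)C)CC[C@]2(C)O | intermediate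
19 | (5R,6R,7Z,10S)-10-hydroxy-10-methyl-7-[1-(TBS-oxy)propan-2-ylidene]-6-[3-(TBS-oxy)propyl]spiro[4.5]decan-1-one | O=C1CCC[C@]12[C@H](CCCO[Si](C)(C)C(C)(C)C)/C(=C(/C)CO[Si](C)(C)C(C)(C)C)CC[C@]2(C)O | intermediate
20 | (1E,5S,6R,7Z,10S)-2,4,6-triisopropylbenzenesulfonylhydrazone of 19 | CC(C)c1cc(C(C)C)c(S(=O)(=O)N/N=C2\CCC[C@]23[C@H](CCCO[Si](C)(C)C(C)(C)C)/C(=C(/C)CO[Si](C)(C)C(C)(C)C)CC[C@]3(C)O)c(C(C)C)c1 | intermediate
21 | C1 vinyllithium alkoxide | [Li+].[Li]C1=CCC[C@]12[C@H](CCCO[Si](C)(C)C(C)(C)C)/C(=C(/C)CO[Si](C)(C)C(C)(C)C)CC[C@]2(C)[O-] | intermediate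
22 | (5R,6R,7Z,10S)-10-methyl-7-[1-(TBS-oxy)propan-2-ylidene]-6-[3-(TBS-oxy)propyl]spiro[4.5]dec-1-en-10-ol | C1=CCC[C@]12[C@H](CCCO[Si](C)(C)C(C)(C)C)/C(=C(/C)CO[Si](C)(C)C(C)(C)C)CC[C@]2(C)O | intermediate
23 | (1R,2S,5S,6R,7Z,10S)-1,2-epoxy-10-methyl-7-[1-(TBS-oxy)propan-2-ylidene]-6-[3-(TBS-oxy)propyl]spiro[4.5]decan-10-ol | O1[C@H]2CC[C@]3([C@H](CCCO[Si](C)(C)C(C)(C)C)/C(=C(/C)CO[Si](C)(C)C(C)(C)C)CC[C@]3(C)O)[C@@H]12 | intermediate
24 | 3-(trimethylsilyl)prop-2-yn-1-ol | C[Si](C)(C)C#CCO | starting material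
25 | (2Z)-2-(tributylstannyl)-3-(trimethylsilyl)prop-2-en-1-ol | OC/C(=C/[Si](C)(C)C)[Sn](CCCC)(CCCC)CCCC | intermediate
26 | lithium alkoxide vinyllithium from 25 | [Li+].[Li]/C(C[O-])=C\[Si](C)(C)C | intermediate
27 | (1S,2S,5S,6R,7Z,10S)-2-[(1E)-3-hydroxy-1-(trimethylsilyl)prop-1-en-2-yl]-10-methyl-7-[1-(TBS-oxy)propan-2-ylidene]-6-[3-(TBS-oxy)propyl]spiro[4.5]decane-1,10-diol | C[Si](C)(C)/C=C(/CO)[C@@H]1CC[C@]2([C@H](CCCO[Si](C)(C)C(C)(C)C)/C(=C(/C)CO[Si](C)(C)C(C)(C)C)CC[C@]2(C)O)[C@H]1O | intermediate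
28 | (1S,2S,5S,6R,7Z,10S)-2-[(1E)-3-acetoxy-1-(trimethylsilyl)prop-1-en-2-yl]-10-methyl-7-[1-(TBS-oxy)propan-2-ylidene]-6-[3-(TBS-oxy)propyl]spiro[4.5]decane-1,10-diol | C[Si](C)(C)/C=C(/COC(C)=O)[C@@H]1CC[C@]2([C@H](CCCO[Si](C)(C)C(C)(C)C)/C(=C(/C)CO[Si](C)(C)C(C)(C)C)CC[C@]2(C)O)[C@H]1O | intermediate
29 | (1S,2S,5S,6R,7Z,10S)-2-[(1E)-3-acetoxy-1-iodoprop-1-en-2-yl]-10-methyl-7-[1-(TBS-oxy)propan-2-ylidene]-6-[3-(TBS-oxy)propyl]spiro[4.5]decane-1,10-diol | I/C=C(/COC(C)=O)[C@@H]1CC[C@]2([C@H](CCCO[Si](C)(C)C(C)(C)C)/C(=C(/C)CO[Si](C)(C)C(C)(C)C)CC[C@]2(C)O)[C@H]1O | intermediate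
30 | 7-methyl-3-methylideneocta-1,6-diene (myrcene) | C=CC(=C)CCC=C(C)C | starting material
31 | (1S,2S,5S,6R,7Z,10S)-2-[(2E,4E)-1-acetoxy-10-methyl-6-methylideneundeca-2,4,9-trien-2-yl]-10-methyl-7-[1-(TBS-oxy)propan-2-ylidene]-6-[3-(TBS-oxy)propyl]spiro[4.5]decane-1,10-diol | C=C(/C=C/C=C(/COC(C)=O)[C@@H]1CC[C@]2([C@H](CCCO[Si](C)(C)C(C)(C)C)/C(=C(/C)CO[Si](C)(C)C(C)(C)C)CC[C@]2(C)O)[C@H]1O)CCC=C(C)C | intermediate
32 | (1S,2S,5S,6R,7Z,10S)-2-[(2E,4E)-1-acetoxy-10-methyl-6-methylideneundeca-2,4,9-trien-2-yl]-7-(1-hydroxypropan-2-ylidene)-6-(3-hydroxypropyl)-10-methylspiro[4.5]decane-1,10-diol | C=C(/C=C/C=C(/COC(C)=O)[C@@H]1CC[C@]2([C@H](CCCO)/C(=C(/C)CO)CC[C@]2(C)O)[C@H]1O)CCC=C(C)C | intermediate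
33 | (2Z)-2-[(1S,2S,5S,6R,10S)-2-[(2E,4E)-1-acetoxy-10-methyl-6-methylideneundeca-2,4,9-trien-2-yl]-1,10-dihydroxy-6-(3-hydroxypropyl)-10-methylspiro[4.5]decan-7-ylidene]propanal (CNP0204268.2) | C=C(/C=C/C=C(/COC(C)=O)[C@@H]1CC[C@]2([C@H](CCCO)/C(=C(/C)C=O)CC[C@]2(C)O)[C@H]1O)CCC=C(C)C | target

## Step count

Total steps: 20. Longest linear sequence: 19 (steps 1–13 and 15–20; step 14 is a one-step branch).

## Three steps most likely to fail, with fallbacks

Step 9 (key cascade). The alkene carries two allylic oxygens and is hindered, and NIS or the transient silyl triflimide could attack the alkenylcyclobutanol before the alkyne is engaged. The fallback sets out from 16 and comes back at 18, and it separates the carbon–carbon bond formation from the halogenation. Compound 16 is treated with Ph3PAuNTf2 (1.05 equiv) and 2,6-di-tert-butyl-4-methylpyridine in CH2Cl2 with no iodine source, then quenched with MeOH/Et3N. This gives the isolable (triphenylphosphine)gold vinyl complex of the spiro ketone, C10 oxygen carried as a methoxydimethylsilyl ether F1. Purified F1 is iododeaurated with NIS at −40 °C to the methoxydimethylsilyl ether of 18 F2, and PPTS/MeOH in the same flask removes the silyl group to give 18.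

Step 15 (epoxide opening). A branched alkenyllithium has to attack a cyclopentene oxide next to a quaternary centre in the presence of BF3. The fallback sets out from 23 and comes back at 27, and it builds the alkenyl unit on the ring instead of delivering it intact. Lithium (trimethylsilyl)acetylide with BF3·OEt2 (THF, −78 °C), a much smaller nucleophile, opens 23 at C2 to the trans-2-[(trimethylsilyl)ethynyl]spiro diol F3. Ti(OiPr)4 and i-PrMgCl (excess, Et2O, −50 °C) then convert the silylalkyne into its titanium–alkyne complex, which adds monomeric formaldehyde at the alkyne carbon remote from silicon. Hydrolysis gives the syn hydro-hydroxymethylation product, which is 27 (silicon cis to C2).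

Step 18 (Heck reaction with myrcene). The π-allylpalladium formed after insertion into the diene can be trapped instead of undergoing β-hydride elimination, and the allylic acetate can ionise. The fallback sets out from 29 and comes back at 31, and it uses a preformed dienyl nucleophile. 6-Methylhept-5-en-2-one is converted by LiN(i-Pr)2 and PhNTf2 (THF, −78 °C) into 6-methylhepta-1,5-dien-2-yl triflate F4. Stille coupling of F4 with (E)-1,2-bis(tributylstannyl)ethene (Pd(PPh3)4, LiCl, THF, 60 °C) gives tributyl[(1E)-7-methyl-3-methylideneocta-1,6-dien-1-yl]stannane F5. Stille coupling of 29 with F5 (Pd2(dba)3, AsPh3, NMP, rt) gives 31 with retention at both alkenes.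

## Further compounds

F1 | step 9 | (triphenylphosphine)gold vinyl complex of the spiro ketone, gold trans to C6, C10–O–SiMe2–OMe | O=C1CCC[C@]12[C@H](CCCO[Si](C)(C)C(C)(C)C)/C(=C(/[Au-][P+](c3ccccc3)(c3ccccc3)c3ccccc3)CO[Si](C)(C)C(C)(C)C)CC[C@]2(C)O[Si](C)(C)OC
F2 | step 9 | methoxydimethylsilyl ether of 18 | O=C1CCC[C@]12[C@H](CCCO[Si](C)(C)C(C)(C)C)/C(=C(/I)CO[Si](C)(C)C(C)(C)C)CC[C@]2(C)O[Si](C)(C)OC
F3 | step 15 | (1S,2S,5S,6R,7Z,10S)-10-methyl-7-[1-(TBS-oxy)propan-2-ylidene]-6-[3-(TBS-oxy)propyl]-2-[(trimethylsilyl)ethynyl]spiro[4.5]decane-1,10-diol | C[Si](C)(C)C#C[C@@H]1CC[C@]2([C@H](CCCO[Si](C)(C)C(C)(C)C)/C(=C(/C)CO[Si](C)(C)C(C)(C)C)CC[C@]2(C)O)[C@H]1O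
F4 | step 18 | 6-methylhepta-1,5-dien-2-yl trifluoromethanesulfonate | C=C(OS(=O)(=O)C(F)(F)F)CCC=C(C)C
F5 | step 18 | tributyl[(1E)-7-methyl-3-methylideneocta-1,6-dien-1-yl]stannane | CCCC[Sn](CCCC)(CCCC)/C=C/C(=C)CCC=C(C)C
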